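## Retrosynthetic overview

1. The target comes from O-desilylation of quinone 39, and 39 from an anodic oxidative ring closure of the acyclic (3Z)-2,5-bis(silyloxy)hepta-1,3,5-triene 36. This closure makes the ring bond between the CH carbon and the methyl-bearing carbon (C3–C2; C1 is the carbonyl between C2 and the side-chain carbon C6, C4 the other carbonyl).
2. Enabling feature: C2 and C3 are the α-carbons of the two ring carbonyls C1 and C4, and C5=C6 is a cis-olefin carrying both carbonyl carbons. The six-membered ring is therefore the oxidative α,α′-coupling product of a (Z)-ene-1,4-dione, which is the singlet-oxygen opening product of a 2-ethyl-5-methyl-3-alkylfuran; this temporary ring sets the Z geometry and the 2,6-pattern.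
3. Furan 33 comes from the C5′–C6′ bond, made by catalytic asymmetric alkenylzinc addition of dienyl iodide 18 to aldehyde 28; 28 comes from the alkenylalane of but-3-yn-1-ol and furylmethyl chloride 24 (Paal–Knorr furan).
4. Iodide 18 comes from ethynyl oxolane 10 by two zirconium-catalysed carboaluminations and one Negishi coupling, so all three trisubstituted olefins are set (E) from alkynes.
5. Ring order: the oxolane first (step 4; Noyori reduction sets C12′, Shi epoxidation sets C14′, 5-endo epoxide opening closes the ring), then the temporary furan (step 11), then the quinone ring last (step 20).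

Key step: step 20

Remark: the quinone ring is numbered C1 (carbonyl between the substituted carbons), C2 (C–CH3), C3 (CH), C4 (carbonyl), C5 (CH), C6 (C–side chain), the side chain C1′–C15′ from the ring outward, and R* denotes the group (2E,5S,6E,10E)-5-acetoxy-3,7-dimethyl-11-[(2S,4S)-5,5-dimethyl-4-(triethylsilyloxy)oxolan-2-yl]dodeca-2,6,10-trien-1-yl.

## Route

Step 1
Reactants: 1 4-methylpent-3-enoic acid
Product: 3 N-methoxy-N-methyl-4-methylpent-3-enamide, via acyl imidazole 2 (not isolated)
Conditions: CDI, CH2Cl2, 0 °C to rt; then MeNHOMe·HCl, rt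
Reagents that add atoms: N,O-dimethylhydroxylamine hydrochloride, CNOC.Cl
Why: Amide formation through the acyl imidazole is a mild, non-isomerising way to the Weinreb amide of a β,γ-unsaturated acid.

Step 2
Reactants: 3 N-methoxy-N-methyl-4-methylpent-3-enamide; 4 lithium (trimethylsilyl)acetylide
Product: 5 6-methyl-1-(trimethylsilyl)hept-5-en-1-yn-3-one
Conditions: 4 (0.5 M in THF), THF, −78 to −20 °C; aq. NH4Cl
Reagents that add atoms: none
Why: Weinreb ketone synthesis, in which the chelated tetrahedral adduct prevents over-addition and the weakly basic acetylide should leave the skipped olefin in place.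

Step 3
Reactants: 5 6-methyl-1-(trimethylsilyl)hept-5-en-1-yn-3-one
Product: 7 (3S)-6-methylhept-5-en-1-yn-3-ol, via TMS-alkynol 6 (not isolated)
Conditions: Ru[(S,S)-TsDPEN](p-cymene) (1 mol %), i-PrOH, rt; then K2CO3, MeOH, rt
Reagents that add atoms: none
Why: Noyori asymmetric transfer hydrogenation of an alkynyl ketone, in which the (S,S)-catalyst should give the (S)-propargylic alcohol (the alkyne takes the place of the aryl group of the usual model), followed by base-mediated C-desilylation.

Step 4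
Reactants: 7 (3S)-6-methylhept-5-en-1-yn-3-ol
Product: 9 (3S,5S)-5-ethynyl-2,2-dimethyloxolan-3-ol, via epoxy alcohol 8 (not isolated)
Conditions: ent-Shi ketone (L-fructose-derived, 30 mol %), Oxone, K2CO3, Bu4NHSO4, MeCN/dimethoxymethane/aq. Na2B4O7 buffer, 0 °C; extractive work-up, then CSA (10 mol %), CH2Cl2, 0 °C
Reagents that add atoms: Oxone (potassium peroxymonosulfate), [K+].[O-]S(=O)(=O)OO
Why: Shi asymmetric epoxidation of the only olefin (catalyst control, the L-series ketone giving the (S)-epoxide at the CH carbon) followed by acid-catalysed 5-endo epoxide opening by the C12′ hydroxyl at the tertiary carbon, which retains both C–O stereocentres and so should give the cis (3S,5S) oxolane.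

Step 5
Reactants: 9 (3S,5S)-5-ethynyl-2,2-dimethyloxolan-3-ol
Product: 10 (3S,5S)-5-ethynyl-2,2-dimethyl-3-(triethylsilyloxy)oxolane
Conditions: TESCl, imidazole, DMAP (cat.), CH2Cl2, rt
Reagents that add atoms: chlorotriethylsilane, CC[Si](Cl)(CC)CC
Why: Standard silylation of a secondary alcohol, giving an ether that survives the organometallic steps and is removed last under mild acid fluoride.

Step 6
Reactants: 10 (3S,5S)-5-ethynyl-2,2-dimethyl-3-(triethylsilyloxy)oxolane
Product: 12 (3S,5S)-5-[(1E)-1-iodoprop-1-en-2-yl]-2,2-dimethyl-3-(triethylsilyloxy)oxolane, via alkenylalane 11 (not isolated)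
Conditions: Me3Al (3 equiv), Cp2ZrCl2 (0.3 equiv), CH2Cl2, 0 °C to rt; then I2, THF, −30 °C
Reagents that add atoms: trimethylaluminium, C[Al](C)C; iodine, II
Why: Negishi zirconium-catalysed carboalumination adds CH3 and Al syn across the terminal alkyne with CH3 on the internal carbon, and iodinolysis retains the (E) geometry of the C10′=C11′ olefin.

Step 7
Reactants: 12 (3S,5S)-5-[(1E)-1-iodoprop-1-en-2-yl]-2,2-dimethyl-3-(triethylsilyloxy)oxolane; 13 (4-bromobut-1-yn-1-yl)trimethylsilane
Product: 15 (3S,5S)-2,2-dimethyl-3-(triethylsilyloxy)-5-[(2E)-7-(trimethylsilyl)hept-2-en-6-yn-2-yl]oxolane, via alkylzinc bromide 14 (not isolated)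
Conditions: 13, Zn dust, LiCl, THF, 50 °C; then 12, Pd(dppf)Cl2 (5 mol %), THF, rt to 45 °C
Reagents that add atoms: none
Why: Negishi sp3–sp2 cross-coupling of a primary alkylzinc halide with an alkenyl iodide, which proceeds with retention of olefin geometry.

Step 8
Reactants: 15 (3S,5S)-2,2-dimethyl-3-(triethylsilyloxy)-5-[(2E)-7-(trimethylsilyl)hept-2-en-6-yn-2-yl]oxolane
Product: 16 (3S,5S)-5-[(2E)-hept-2-en-6-yn-2-yl]-2,2-dimethyl-3-(triethylsilyloxy)oxolane
Conditions: K2CO3, MeOH/THF, rt
Reagents that add atoms: none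
Why: Base-mediated protodesilylation of an alkynylsilane, to which the secondary triethylsilyl ether should be stable.

Step 9
Reactants: 16 (3S,5S)-5-[(2E)-hept-2-en-6-yn-2-yl]-2,2-dimethyl-3-(triethylsilyloxy)oxolane
Product: 18 (3S,5S)-5-[(2E,6E)-7-iodo-6-methylhepta-2,6-dien-2-yl]-2,2-dimethyl-3-(triethylsilyloxy)oxolane, via alkenylalane 17 (not isolated)
Conditions: Me3Al (3 equiv), Cp2ZrCl2 (0.3 equiv), CH2Cl2, 0 °C to rt; then I2, THF, −30 °C
Reagents that add atoms: trimethylaluminium, C[Al](C)C; iodine, II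
Why: A second Negishi carboalumination–iodinolysis sets the (E)-C6′=C7′ olefin by syn addition, the existing trisubstituted olefin being inert.

Step 10
Reactants: 19 ethyl 3-oxopentanoate; 20 chloroacetone
Product: 21 ethyl 4-oxo-2-propanoylpentanoate
Conditions: K2CO3, NaI (cat.), acetone, reflux
Reagents that add atoms: none
Why: C-alkylation of a β-keto ester enolate with an α-halo ketone gives the 1,4-diketone in which the ester sits next to the propanoyl group.

Step 11
Reactants: 21 ethyl 4-oxo-2-propanoylpentanoate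
Product: 22 ethyl 2-ethyl-5-methylfuran-3-carboxylate
Conditions: p-TsOH·H2O (cat.), toluene, reflux, Dean–Stark
Reagents that add atoms: none
Why: Paal–Knorr furan synthesis, which places ethyl at the furan carbon next to the ester-bearing carbon and methyl at the far carbon without ambiguity.

Step 12
Reactants: 22 ethyl 2-ethyl-5-methylfuran-3-carboxylate
Product: 23 (2-ethyl-5-methylfuran-3-yl)methanol
Conditions: LiAlH4, THF, 0 °C
Reagents that add atoms: none
Why: Hydride reduction of an ester to the primary alcohol.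

Step 13
Reactants: 23 (2-ethyl-5-methylfuran-3-yl)methanol
Product: 24 3-(chloromethyl)-2-ethyl-5-methylfuran
Conditions: NCS, PPh3, CH2Cl2, −20 to 0 °C; used at once
Reagents that add atoms: N-chlorosuccinimide, ClN1C(=O)CCC1=O
Why: Appel-type chlorination under neutral conditions suits an acid-sensitive, ionisation-prone furylmethyl chloride.

Step 14
Reactants: 25 but-3-yn-1-ol; 24 3-(chloromethyl)-2-ethyl-5-methylfuran
Product: 27 (3E)-5-(2-ethyl-5-methylfuran-3-yl)-3-methylpent-3-en-1-ol, via alkenylalane 26 (not isolated)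
Conditions: 25, Me3Al (3 equiv), Cp2ZrCl2 (0.25 equiv), CH2Cl2, 0 °C to rt; then 24, Pd(PPh3)4 (5 mol %), THF, rt
Reagents that add atoms: trimethylaluminium, C[Al](C)C
Why: Negishi carboalumination of the homopropargylic alcohol (carried as its aluminium alkoxide) followed by palladium-catalysed cross-coupling of the alkenylalane with the benzylic-type chloride sets the (E)-C2′=C3′ olefin and the C1′–C2′ bond.

Step 15
Reactants: 27 (3E)-5-(2-ethyl-5-methylfuran-3-yl)-3-methylpent-3-en-1-ol
Product: 28 (3E)-5-(2-ethyl-5-methylfuran-3-yl)-3-methylpent-3-enal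
Conditions: Dess–Martin periodinane, NaHCO3, CH2Cl2, 0 °C; used at once
Reagents that add atoms: none
Why: Buffered Dess–Martin oxidation gives the β,γ-unsaturated aldehyde without acid or base that would move the olefin into conjugation.

Step 16
Reactants: 18 (3S,5S)-5-[(2E,6E)-7-iodo-6-methylhepta-2,6-dien-2-yl]-2,2-dimethyl-3-(triethylsilyloxy)oxolane; 28 (3E)-5-(2-ethyl-5-methylfuran-3-yl)-3-methylpent-3-enal
Product: 32 (2E,5S,6E,10E)-1-(2-ethyl-5-methylfuran-3-yl)-3,7-dimethyl-11-[(2S,4S)-5,5-dimethyl-4-(triethylsilyloxy)oxolan-2-yl]dodeca-2,6,10-trien-5-ol, via alkenyllithium 29 (not isolated), via alkenylzinc chloride 30 (not isolated), via alkenyl(butyl)zinc 31 (not isolated)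
Conditions: 18, t-BuLi (2.0 equiv), Et2O, −78 °C; ZnCl2 (1.0 equiv), −78 to 0 °C; n-BuLi (1.0 equiv), −78 °C; N,N,N′,N′-tetraethylethylenediamine (0.8 equiv), toluene; (+)-MIB (10 mol %), then 28, 0 °C
Reagents that add atoms: none
Why: Catalytic asymmetric alkenylzinc addition to an aldehyde under amino-alcohol control, in which lithium–iodine exchange and transmetalation keep the (E) geometry, the diamine sequesters lithium halides that would promote the racemic pathway, and the (+)-ligand should send the alkenyl group to the Re face to set C5′ as (S) (the (−)-ligand delivers to the Si face).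

Step 17
Reactants: 32 (2E,5S,6E,10E)-1-(2-ethyl-5-methylfuran-3-yl)-3,7-dimethyl-11-[(2S,4S)-5,5-dimethyl-4-(triethylsilyloxy)oxolan-2-yl]dodeca-2,6,10-trien-5-ol
Product: 33 2-ethyl-5-methyl-3-R*-furan
Conditions: Ac2O, pyridine, DMAP (cat.), CH2Cl2, 0 °C
Reagents that add atoms: acetic anhydride, CC(=O)OC(C)=O
Why: Acylation of the only free hydroxyl installs the C5′ acetate with retention, the C14′ oxygen being silylated.

Step 18
Reactants: 33 2-ethyl-5-methyl-3-R*-furan
Product: 35 (3Z)-4-R*-hept-3-ene-2,5-dione, via endoperoxide 34 (not isolated)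
Conditions: O2, tetraphenylporphyrin (cat.), visible light, CH2Cl2, −78 °C, stopped when the furan is consumed; then Me2S, −78 to 0 °C
Reagents that add atoms: dioxygen (singlet), O=O
Why: [4+2] photooxygenation of a 2,5-dialkylfuran, which should be far faster than the ene reaction of trisubstituted olefins, followed by reduction of the endoperoxide, which unveils the cis-enedione with the Z geometry dictated by the former ring.

Step 19
Reactants: 35 (3Z)-4-R*-hept-3-ene-2,5-dione
Product: 36 (3Z,5Z)-2,5-bis(tert-butyldimethylsilyloxy)-4-R*-hepta-1,3,5-triene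
Conditions: TBSOTf (2.4 equiv), Et3N (4 equiv), CH2Cl2, −78 to −20 °C; filtration through basic alumina
Reagents that add atoms: tert-butyldimethylsilyl trifluoromethanesulfonate, CC(C)(C)[Si](C)(C)OS(=O)(=O)C(F)(F)F
Why: Soft enolisation of both enone carbonyls with silyl triflate and amine, which under kinetic control should deprotonate the α′ positions (acetyl CH3 and propanoyl CH2) to give the cross-conjugated 2-silyloxydiene units; the enol ether geometry is inconsequential.

Step 20
Reactants: 36 (3Z,5Z)-2,5-bis(tert-butyldimethylsilyloxy)-4-R*-hepta-1,3,5-triene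
Product: 39 2-methyl-6-R*-cyclohexa-2,5-diene-1,4-dione, via cyclohexenedione 37 (not isolated), via hydroquinone 38 (not isolated)
Conditions: divided cell, reticulated vitreous carbon anode, Pt cathode, constant current (about 0.5 mA cm−2, 4.2 F mol−1), LiClO4 (0.1 M), (4-BrC6H4)3N (10 mol %), 2,6-lutidine (4 equiv), MeCN/CH2Cl2/i-PrOH (6:3:1), 0 °C
Reagents that add atoms: none
Why: Proposed new method: one-electron oxidation at the anode (directly or through the triarylamine mediator) should take an electron from the conjugated 2,5-bis(silyloxy)triene, and the radical cation should close by bonding its two terminal enol-ether carbons (the CH2 terminus, the future ring CH, and the CHCH3 terminus, the future ring C–CH3); loss of both silyl groups to i-PrOH and a second electron give cyclohexenedione 37, whose enolisation to hydroquinone 38 and further two-electron oxidation deliver quinone 39, four electrons in all. The closest known reaction types are the intramolecular anodic coupling of two enol ethers and the coupling of silyl bis-enol ethers to 1,4-diketones by one-electron oxidants, together with the routine anodic oxidation of hydroquinones; new is their use on a conjugated bis(silyloxy)triene to build a ring at the aromatic oxidation level. The six-membered carbocycle closes in a 6-endo-trig radical-cation mode, formally the 6π closure of a (3Z)-hexatriene radical cation. No stereocentre is created that survives, since the CH(CH3) centre of 37 is erased on aromatisation and the three side-chain stereocentres are remote from the electroactive unit. The step needs chemoselective oxidation of the triene beside three trisubstituted olefins, which the expected lower oxidation potential of the bis(silyloxy)triene and the potential ceiling of the mediator should secure, and it needs ring closure to outrun solvent capture or proton loss, which the (Z)-central olefin inherited from the furan should secure by holding the two termini within bonding distance. The 2,6-pattern of the quinone follows from the substitution of the furan, because in 35 the ethyl ketone sits next to the carbon that bears the side chain.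

Step 21
Reactants: 39 2-methyl-6-R*-cyclohexa-2,5-diene-1,4-dione
Product: 40 2-[(2E,5S,6E,10E)-5-acetoxy-11-{(2S,4S)-4-hydroxy-5,5-dimethyloxolan-2-yl}-3,7-dimethyldodeca-2,6,10-trien-1-yl]-6-methylcyclohexa-2,5-diene-1,4-dione
Conditions: HF·pyridine, pyridine, THF, 0 °C
Reagents that add atoms: none
Why: Buffered fluoride cleavage of the secondary triethylsilyl ether under mildly acidic conditions that the quinone and the allylic acetate should tolerate.

## Compound list

1 | 4-methylpent-3-enoic acid | CC(C)=CCC(=O)O | starting material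
2 | 1-(imidazol-1-yl)-4-methylpent-3-en-1-one | CC(C)=CCC(=O)n1ccnc1 | intermediate
3 | N-methoxy-N-methyl-4-methylpent-3-enamide | CC(C)=CCC(=O)N(C)OC | intermediate
4 | lithium (trimethylsilyl)acetylide | [Li]C#C[Si](C)(C)C | starting material
5 | 6-methyl-1-(trimethylsilyl)hept-5-en-1-yn-3-one | CC(C)=CCC(=O)C#C[Si](C)(C)C | intermediate
6 | (3S)-6-methyl-1-(trimethylsilyl)hept-5-en-1-yn-3-ol | C[Si](C)(C)C#C[C@@H](O)CC=C(C)C | intermediate
7 | (3S)-6-methylhept-5-en-1-yn-3-ol | C#C[C@@H](O)CC=C(C)C | intermediate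
8 | (2S)-1-[(2S)-3,3-dimethyloxiran-2-yl]but-3-yn-2-ol | C#C[C@@H](O)C[C@@H]1OC1(C)C | intermediate
9 | (3S,5S)-5-ethynyl-2,2-dimethyloxolan-3-ol (cis) | C#C[C@@H]1C[C@H](O)C(C)(C)O1 | intermediate
10 | (3S,5S)-5-ethynyl-2,2-dimethyl-3-(triethylsilyloxy)oxolane | C#C[C@@H]1C[C@H](O[Si](CC)(CC)CC)C(C)(C)O1 | intermediate
11 | dimethyl{(1E)-2-[(2S,4S)-5,5-dimethyl-4-(triethylsilyloxy)oxolan-2-yl]prop-1-en-1-yl}alumane | C[Al](C)/C=C(\C)[C@@H]1C[C@H](O[Si](CC)(CC)CC)C(C)(C)O1 | intermediate
12 | (3S,5S)-5-[(1E)-1-iodoprop-1-en-2-yl]-2,2-dimethyl-3-(triethylsilyloxy)oxolane | I/C=C(\C)[C@@H]1C[C@H](O[Si](CC)(CC)CC)C(C)(C)O1 | intermediate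
13 | (4-bromobut-1-yn-1-yl)trimethylsilane | C[Si](C)(C)C#CCCBr | starting material
14 | [4-(trimethylsilyl)but-3-yn-1-yl]zinc bromide | C[Si](C)(C)C#CCC[Zn]Br | intermediate
15 | (3S,5S)-2,2-dimethyl-3-(triethylsilyloxy)-5-[(2E)-7-(trimethylsilyl)hept-2-en-6-yn-2-yl]oxolane | C[Si](C)(C)C#CCC/C=C(\C)[C@@H]1C[C@H](O[Si](CC)(CC)CC)C(C)(C)O1 | intermediate
16 | (3S,5S)-5-[(2E)-hept-2-en-6-yn-2-yl]-2,2-dimethyl-3-(triethylsilyloxy)oxolane | C#CCC/C=C(\C)[C@@H]1C[C@H](O[Si](CC)(CC)CC)C(C)(C)O1 | intermediate
17 | dimethyl{(1E,5E)-2-methyl-6-[(2S,4S)-5,5-dimethyl-4-(triethylsilyloxy)oxolan-2-yl]hepta-1,5-dien-1-yl}alumane | C[Al](C)/C=C(\C)CC/C=C(\C)[C@@H]1C[C@H](O[Si](CC)(CC)CC)C(C)(C)O1 | intermediate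
18 | (3S,5S)-5-[(2E,6E)-7-iodo-6-methylhepta-2,6-dien-2-yl]-2,2-dimethyl-3-(triethylsilyloxy)oxolane | I/C=C(\C)CC/C=C(\C)[C@@H]1C[C@H](O[Si](CC)(CC)CC)C(C)(C)O1 | intermediate
19 | ethyl 3-oxopentanoate | CCC(=O)CC(=O)OCC | starting material
20 | chloroacetone | CC(=O)CCl | starting material
21 | ethyl 4-oxo-2-propanoylpentanoate (racemic) | CCC(=O)C(CC(C)=O)C(=O)OCC | intermediate
22 | ethyl 2-ethyl-5-methylfuran-3-carboxylate | CCc1oc(C)cc1C(=O)OCC | intermediate
23 | (2-ethyl-5-methylfuran-3-yl)methanol | CCc1oc(C)cc1CO | intermediate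
24 | 3-(chloromethyl)-2-ethyl-5-methylfuran | CCc1oc(C)cc1CCl | intermediate
25 | but-3-yn-1-ol | C#CCCO | starting material
26 | dimethylaluminium (3E)-4-(dimethylalumanyl)-3-methylbut-3-en-1-olate | C[Al](C)OCC/C(C)=C/[Al](C)C | intermediate
27 | (3E)-5-(2-ethyl-5-methylfuran-3-yl)-3-methylpent-3-en-1-ol | CCc1oc(C)cc1C/C=C(\C)CCO | intermediate
28 | (3E)-5-(2-ethyl-5-methylfuran-3-yl)-3-methylpent-3-enal | CCc1oc(C)cc1C/C=C(\C)CC=O | intermediate
29 | alkenyllithium from 18 (lithium in place of iodine) | [Li]/C=C(\C)CC/C=C(\C)[C@@H]1C[C@H](O[Si](CC)(CC)CC)C(C)(C)O1 | intermediate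
30 | alkenylzinc chloride from 29 | Cl[Zn]/C=C(\C)CC/C=C(\C)[C@@H]1C[C@H](O[Si](CC)(CC)CC)C(C)(C)O1 | intermediate
31 | alkenyl(butyl)zinc from 30 | CCCC[Zn]/C=C(\C)CC/C=C(\C)[C@@H]1C[C@H](O[Si](CC)(CC)CC)C(C)(C)O1 | intermediate
32 | (2E,5S,6E,10E)-1-(2-ethyl-5-methylfuran-3-yl)-3,7-dimethyl-11-[(2S,4S)-5,5-dimethyl-4-(triethylsilyloxy)oxolan-2-yl]dodeca-2,6,10-trien-5-ol | CCc1oc(C)cc1C/C=C(\C)C[C@H](O)/C=C(\C)CC/C=C(\C)[C@@H]1C[C@H](O[Si](CC)(CC)CC)C(C)(C)O1 | intermediate
33 | 2-ethyl-5-methyl-3-R*-furan (acetate of 32) | CCc1oc(C)cc1C/C=C(\C)C[C@H](OC(C)=O)/C=C(\C)CC/C=C(\C)[C@@H]1C[C@H](O[Si](CC)(CC)CC)C(C)(C)O1 | intermediate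
34 | 1-ethyl-4-methyl-6-R*-2,3,7-trioxabicyclo[2.2.1]hept-5-ene (bridgehead diastereomers) | CCC12OOC(C)(O1)C=C2C/C=C(\C)C[C@H](OC(C)=O)/C=C(\C)CC/C=C(\C)[C@@H]3C[C@H](O[Si](CC)(CC)CC)C(C)(C)O3 | intermediate
35 | (3Z)-4-R*-hept-3-ene-2,5-dione | CCC(=O)/C(C/C=C(\C)C[C@H](OC(C)=O)/C=C(\C)CC/C=C(\C)[C@@H]1C[C@H](O[Si](CC)(CC)CC)C(C)(C)O1)=C\C(C)=O | intermediate
36 | (3Z,5Z)-2,5-bis(tert-butyldimethylsilyloxy)-4-R*-hepta-1,3,5-triene | C=C(O[Si](C)(C)C(C)(C)C)/C=C(C/C=C(\C)C[C@H](OC(C)=O)/C=C(\C)CC/C=C(\C)[C@@H]1C[C@H](O[Si](CC)(CC)CC)C(C)(C)O1)\C(O[Si](C)(C)C(C)(C)C)=C\C | intermediate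
37 | 2-methyl-6-R*-cyclohex-5-ene-1,4-dione (C2 epimers) | CC1CC(=O)C=C(C/C=C(\C)C[C@H](OC(C)=O)/C=C(\C)CC/C=C(\C)[C@@H]2C[C@H](O[Si](CC)(CC)CC)C(C)(C)O2)C1=O | intermediate
38 | 2-methyl-6-R*-benzene-1,4-diol | Cc1cc(O)cc(C/C=C(\C)C[C@H](OC(C)=O)/C=C(\C)CC/C=C(\C)[C@@H]2C[C@H](O[Si](CC)(CC)CC)C(C)(C)O2)c1O | intermediate
39 | 2-methyl-6-R*-cyclohexa-2,5-diene-1,4-dione | CC1=CC(=O)C=C(C/C=C(\C)C[C@H](OC(C)=O)/C=C(\C)CC/C=C(\C)[C@@H]2C[C@H](O[Si](CC)(CC)CC)C(C)(C)O2)C1=O | intermediate
40 | 2-[(2E,5S,6E,10E)-5-acetoxy-11-{(2S,4S)-4-hydroxy-5,5-dimethyloxolan-2-yl}-3,7-dimethyldodeca-2,6,10-trien-1-yl]-6-methylcyclohexa-2,5-diene-1,4-dione | CC(=O)O[C@H](/C=C(\C)CC/C=C(\C)[C@@H]1C[C@H](O)C(C)(C)O1)C/C(C)=C/CC1=CC(=O)C=C(C)C1=O | target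

## Step count and risks

Total step count: 21. Longest linear sequence: 15 steps (steps 1–9 and 16–21, from 1 to 40); the furan branch (steps 10–15) joins at step 16.

Steps most likely to fail:

1. Step 20 (proposed new method). The radical cation may lose a proton from the doubly allylic C1′ methylene or be captured by the alcohol before it cyclises, or the electrode may passivate, so that ring closure does not compete. The fallback uses known pericyclic and dehydrogenation chemistry, sets out from 36 and forms the same ring bond. Heating 36 in degassed toluene (110 °C, sealed tube, BHT) should bring about the thermal disrotatory 6π-electrocyclisation of the (3Z)-triene to 6-methyl-2-R*-1,4-bis(tert-butyldimethylsilyloxy)cyclohexa-1,3-diene F1. DDQ (2,6-lutidine, CH2Cl2, 0 °C) should dehydrogenate it to the hydroquinone bis(silyl) ether 1,4-bis(tert-butyldimethylsilyloxy)-2-methyl-6-R*-benzene F2. TBAF/AcOH (THF, 0 °C) should cleave both aryl silyl ethers and the triethylsilyl ether to the free hydroquinone F3, and Ag2O (Et2O, MgSO4, rt) should oxidise F3 to the quinone. The fallback comes back to the route at 40 and replaces steps 20 and 21.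

2. Step 18. Singlet oxygen may undergo ene reactions with the three trisubstituted olefins before the furan is consumed, or the (Z)-enedione may isomerise or cyclise during peroxide reduction. The fallback sets out from 33 and changes the oxidation from a cycloaddition to a halogen-mediated oxidative methoxylation with an isolable intermediate. NBS (1.0 equiv), NaHCO3, MeOH/THF at −40 °C should convert the furan into the bis-ketal 2-ethyl-2,5-dimethoxy-5-methyl-3-R*-2,5-dihydrofuran F4, which can be purified. Hydrolysis with dilute aqueous oxalic acid in THF at 0 °C should then release the cis-enedione, so the fallback comes back to the route at 35.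

3. Step 16. Enantiofacial control may be poor with an α-unbranched aldehyde, and the organometallic may enolise the β,γ-unsaturated aldehyde or move its olefin into conjugation. The fallback sets out from 18 and 28 and separates bond formation from stereocontrol. Nozaki–Hiyama–Kishi coupling (CrCl2, NiCl2 (cat.), DMSO/THF, rt) should give the allylic alcohol as both C5′ epimers F5. Dess–Martin oxidation should give the enone F6. Corey–Bakshi–Shibata reduction with the (R)-2-methyl-oxazaborolidine and catecholborane (toluene, −78 °C), the trisubstituted alkenyl group acting as the large substituent, should give the (5′S)-alcohol, so the fallback comes back to the route at 32.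

Further compounds
F1 | step 20 | 6-methyl-2-R*-1,4-bis(tert-butyldimethylsilyloxy)cyclohexa-1,3-diene (C6 epimers) | CC1CC(O[Si](C)(C)C(C)(C)C)=CC(C/C=C(\C)C[C@H](OC(C)=O)/C=C(\C)CC/C=C(\C)[C@@H]2C[C@H](O[Si](CC)(CC)CC)C(C)(C)O2)=C1O[Si](C)(C)C(C)(C)C
F2 | step 20 | 1,4-bis(tert-butyldimethylsilyloxy)-2-methyl-6-R*-benzene | Cc1cc(O[Si](C)(C)C(C)(C)C)cc(C/C=C(\C)C[C@H](OC(C)=O)/C=C(\C)CC/C=C(\C)[C@@H]2C[C@H](O[Si](CC)(CC)CC)C(C)(C)O2)c1O[Si](C)(C)C(C)(C)C
F3 | step 20 | 2-[(2E,5S,6E,10E)-5-acetoxy-11-{(2S,4S)-4-hydroxy-5,5-dimethyloxolan-2-yl}-3,7-dimethyldodeca-2,6,10-trien-1-yl]-6-methylbenzene-1,4-diol | Cc1cc(O)cc(C/C=C(\C)C[C@H](OC(C)=O)/C=C(\C)CC/C=C(\C)[C@@H]2C[C@H](O)C(C)(C)O2)c1O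
F4 | step 18 | 2-ethyl-2,5-dimethoxy-5-methyl-3-R*-2,5-dihydrofuran (ketal diastereomers) | CCC1(OC)OC(C)(OC)C=C1C/C=C(\C)C[C@H](OC(C)=O)/C=C(\C)CC/C=C(\C)[C@@H]2C[C@H](O[Si](CC)(CC)CC)C(C)(C)O2
F5 | step 16 | (2E,6E,10E)-1-(2-ethyl-5-methylfuran-3-yl)-3,7-dimethyl-11-[(2S,4S)-5,5-dimethyl-4-(triethylsilyloxy)oxolan-2-yl]dodeca-2,6,10-trien-5-ol (C5 epimers) | CCc1oc(C)cc1C/C=C(\C)CC(O)/C=C(\C)CC/C=C(\C)[C@@H]1C[C@H](O[Si](CC)(CC)CC)C(C)(C)O1
F6 | step 16 | (2E,6E,10E)-1-(2-ethyl-5-methylfuran-3-yl)-3,7-dimethyl-11-[(2S,4S)-5,5-dimethyl-4-(triethylsilyloxy)oxolan-2-yl]dodeca-2,6,10-trien-5-one | CCc1oc(C)cc1C/C=C(\C)CC(=O)/C=C(\C)CC/C=C(\C)[C@@H]1C[C@H](O[Si](CC)(CC)CC)C(C)(C)O1
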